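The ten-membered carbocycle is closed last, by ring-closing metathesis across C4=C5 (germacrane numbering: C1 ring ketone, C3 carbinol, C6/C7 lactone fusion, C8 ester, C10 tertiary carbinol). This is the only C=C of that ring, a Z-trisubstituted alkene flanked by the oxygenated carbons C3 and C6. One operation makes the ring and fixes the alkene geometry, which ring strain should funnel to Z. The precursor is an acyclic diene (C6 vinyl, C4 isopropenyl) on the finished trans α-methylene-γ-lactone. It is assembled from an L-glutamate-derived bromomethyl butenolide, an (R)-citramalate-derived keto aldehyde and methacrolein by Barbier allylation, Mitsunobu esterification with inversion at C8, and a boron aldol.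

Key step: step 15

Remark: the germacrane locants above are used throughout (C11 = lactone α-carbon, C12 = lactone carbonyl, C13 = exocyclic methylene).
Assumption: compounds 1 and 11 are bought as single enantiomers.
Assumption: the Barbier step is taken to give the 8S (anti) alcohol by the chair-transition-state argument in step 12; this sense, and the Re-face sense assumed for (−)-Ipc2BCl in step 14, are predictions, not established facts.

Step 1
Reactants: 1 (5S)-5-(hydroxymethyl)oxolan-2-one
Product: 2 (2S)-5-oxooxolane-2-carbaldehyde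
Conditions: TEMPO (10 mol%), PhI(OAc)2, CH2Cl2, rt
Reagents that add atoms: none
Why: TEMPO/PhI(OAc)2 oxidation takes the primary alcohol to the aldehyde under non-basic conditions without over-oxidation, so the epimerisable α-acyloxy stereocentre (future C6) should be kept.

Step 2
Reactants: 2 (2S)-5-oxooxolane-2-carbaldehyde
Product: 3 (5S)-5-ethenyloxolan-2-one
Conditions: Ph3PCH3Br, KHMDS, THF, −78 °C; then 2, −78 °C to 0 °C
Reagents that add atoms: methyltriphenylphosphonium bromide, C[P+](c1ccccc1)(c1ccccc1)c1ccccc1.[Br-]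
Why: Wittig methylenation with the salt-free ylide at low temperature should convert the aldehyde into the vinyl group (future C5) faster than the α-stereocentre can epimerise.

Step 3
Reactants: 3 (5S)-5-ethenyloxolan-2-one
Product: 5 (5S)-5-ethenyl-3-(phenylselanyl)oxolan-2-one (both C3 epimers), via lithium enolate 4 (not isolated)
Conditions: LDA, THF, −78 °C; PhSeBr, −78 °C
Reagents that add atoms: phenylselanyl bromide, Br[Se]c1ccccc1
Why: Kinetic enolate formation at the only enolisable position (future C11) and electrophilic selenenylation install the selenide needed for later unsaturation; the new centre is inconsequential because step 5 destroys it.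

Step 4
Reactants: 5 (5S)-5-ethenyl-3-(phenylselanyl)oxolan-2-one
Product: 7 (5S)-5-ethenyl-3-(hydroxymethyl)-3-(phenylselanyl)oxolan-2-one (both C3 epimers), via lithium enolate 6 (not isolated)
Conditions: LDA, THF, −78 °C; CH2O (gas), −78 °C; AcOH
Reagents that add atoms: formaldehyde, C=O
Why: The selenium-stabilised enolate undergoes aldol addition to monomeric formaldehyde, which adds the C13 hydroxymethyl carbon at C11; both diastereomers converge in step 5.

Step 5
Reactants: 7 (5S)-5-ethenyl-3-(hydroxymethyl)-3-(phenylselanyl)oxolan-2-one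
Product: 9 (5R)-5-ethenyl-3-(hydroxymethyl)furan-2(5H)-one, via selenoxide 8 (not isolated)
Conditions: 30% H2O2 (excess), THF, 0 °C to rt
Reagents that add atoms: none
Why: Selenoxide syn-elimination is expected to go toward the ring CH2 (C7) and away from the carbinol carbon, giving the endocyclic butenolide; C6 is not involved and its descriptor changes from S to R only through CIP priorities.

Step 6
Reactants: 9 (5R)-5-ethenyl-3-(hydroxymethyl)furan-2(5H)-one
Product: 10 (5R)-3-(bromomethyl)-5-ethenylfuran-2(5H)-one
Conditions: CBr4, PPh3, CH2Cl2, 0 °C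
Reagents that add atoms: carbon tetrabromide, BrC(Br)(Br)Br
Why: Appel bromination converts the primary allylic alcohol into the bromide under neutral conditions that should not enolise the labile γ-position (C6) of the butenolide.

Step 7
Reactants: 11 (2R)-2-hydroxy-2-methylbutanedioic acid [(R)-citramalic acid]
Product: 12 2-[(4R)-2,2,4-trimethyl-5-oxo-1,3-dioxolan-4-yl]acetic acid
Conditions: 2,2-dimethoxypropane, TsOH (cat.), rt
Reagents that add atoms: 2,2-dimethoxypropane, COC(C)(C)OC
Why: Acid-catalysed acetalisation engages the α-hydroxy acid unit selectively as the five-membered dioxolanone, which differentiates the two carboxyl groups without touching the C10 configuration.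

Step 8
Reactants: 12 2-[(4R)-2,2,4-trimethyl-5-oxo-1,3-dioxolan-4-yl]acetic acid
Product: 14 (3R)-3-hydroxy-3-methyloxolan-2-one, via hydroxyethyl dioxolanone 13 (not isolated)
Conditions: BH3·SMe2, THF, 0 °C to rt; MeOH; then TsOH (cat.), CH2Cl2, rt
Reagents that add atoms: none
Why: Borane reduces the free carboxylic acid chemoselectively beside the dioxolanone, and acid-catalysed transacylation then releases acetone and closes the γ-lactone, leaving C10 untouched.

Step 9
Reactants: 14 (3R)-3-hydroxy-3-methyloxolan-2-one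
Product: 15 (3R)-3-methyl-3-(triethylsilyloxy)oxolan-2-one
Conditions: TESOTf, 2,6-lutidine, CH2Cl2, 0 °C
Reagents that add atoms: triethylsilyl trifluoromethanesulfonate, CC[Si](CC)(CC)OS(=O)(=O)C(F)(F)F
Why: Silylation with the silyl triflate protects the tertiary alcohol, which prevents β-elimination and retro-aldol cleavage of the later β-oxy aldehyde and keeps boron off O10 in step 14.

Step 10
Reactants: 15 (3R)-3-methyl-3-(triethylsilyloxy)oxolan-2-one
Product: 16 (3R)-5-hydroxy-3-methyl-3-(triethylsilyloxy)pentan-2-one (in equilibrium with its cyclic hemiketal)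
Conditions: MeLi (1.1 equiv), THF, −78 °C; AcOH, −78 °C
Reagents that add atoms: methyllithium, [Li]C
Why: Addition of methyllithium to the lactone should stop at the lithium lactolate at −78 °C, and a cold acidic quench (before silyl migration can set in) releases the methyl ketone that carries C1 and C2.

Step 11
Reactants: 16 (3R)-5-hydroxy-3-methyl-3-(triethylsilyloxy)pentan-2-one
Product: 17 (3R)-3-methyl-4-oxo-3-(triethylsilyloxy)pentanal
Conditions: TEMPO (10 mol%), PhI(OAc)2, CH2Cl2, rt
Reagents that add atoms: none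
Why: TEMPO/PhI(OAc)2 oxidises the primary alcohol of the open-chain form to the C8 aldehyde; the ketone hemiketal cannot be over-oxidised and the quaternary C10 cannot epimerise.

Step 12
Reactants: 10 (5R)-3-(bromomethyl)-5-ethenylfuran-2(5H)-one; 17 (3R)-3-methyl-4-oxo-3-(triethylsilyloxy)pentanal
Product: 19 (4R,5R)-5-ethenyl-4-[(1S,3R)-1-hydroxy-3-methyl-4-oxo-3-(triethylsilyloxy)pentyl]-3-methylideneoxolan-2-one, via allylzinc bromide 18 (not isolated)
Conditions: Zn dust, THF/sat. aq NH4Cl, 0 °C to rt
Reagents that add atoms: none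
Why: Barbier allylation: the allylzinc should react at its γ-carbon (C7) on the face anti to the C6 vinyl group (7R, trans lactone) through a chair Zimmerman–Traxler transition state with the aldehyde chain equatorial (8S, inverted in step 13), the allylic transposition unveiling the exocyclic methylene, and the aldehyde reacting before the hindered ketone.

Step 13
Reactants: 19 (4R,5R)-5-ethenyl-4-[(1S,3R)-1-hydroxy-3-methyl-4-oxo-3-(triethylsilyloxy)pentyl]-3-methylideneoxolan-2-one; 20 3-methylbutanoic acid (isovaleric acid)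
Product: 21 (1R,3R)-1-[(2R,3R)-2-ethenyl-4-methylidene-5-oxooxolan-3-yl]-3-methyl-4-oxo-3-(triethylsilyloxy)pentyl 3-methylbutanoate
Conditions: PPh3, DIAD, toluene, 0 °C to rt
Reagents that add atoms: none
Why: Mitsunobu esterification displaces the oxyphosphonium ion by isovalerate in an SN2 step with inversion, which turns the 8S carbinol into the required 8R ester while the tertiary silyl ether, ketone and lactone stay inert.

Step 14
Reactants: 21 (1R,3R)-1-[(2R,3R)-2-ethenyl-4-methylidene-5-oxooxolan-3-yl]-3-methyl-4-oxo-3-(triethylsilyloxy)pentyl 3-methylbutanoate; 22 2-methylprop-2-enal (methacrolein)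
Product: 24 (1R,3R,6R)-1-[(2R,3R)-2-ethenyl-4-methylidene-5-oxooxolan-3-yl]-6-hydroxy-3,7-dimethyl-4-oxo-3-(triethylsilyloxy)oct-7-en-1-yl 3-methylbutanoate, via diisopinocampheylboron enolate 23 (not isolated)
Conditions: (−)-Ipc2BCl [from (+)-α-pinene], Et3N, Et2O, −78 °C to 0 °C; 22, −78 °C to −20 °C; MeOH, pH 7 buffer, H2O2, 0 °C
Reagents that add atoms: none
Why: Diisopinocampheylboron-mediated methyl ketone aldol: the ketone can enolise only toward its methyl group (C10 is quaternary), and the chiral borinate is expected to add to the Re face of methacrolein under reagent control, setting 3R, while esters and lactone are not enolised by R2BCl/Et3N.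

Step 15
Reactants: 24 (1R,3R,6R)-1-[(2R,3R)-2-ethenyl-4-methylidene-5-oxooxolan-3-yl]-6-hydroxy-3,7-dimethyl-4-oxo-3-(triethylsilyloxy)oct-7-en-1-yl 3-methylbutanoate
Product: 25 (3aR,4R,6R,9R,10Z,11aR)-9-hydroxy-6,10-dimethyl-3-methylidene-2,7-dioxo-6-(triethylsilyloxy)-2,3,3a,4,5,6,7,8,9,11a-decahydrocyclodeca[b]furan-4-yl 3-methylbutanoate
Conditions: Hoveyda–Grubbs II (15 mol%), 1,4-benzoquinone (30 mol%), toluene (1 mM, slow addition), 80 °C, Ar sparge
Reagents that add atoms: none
Why: Olefin ring-closing metathesis: the Ru alkylidene is expected to load at the monosubstituted C6 vinyl group, engage the 1,1-disubstituted C4 isopropenyl alkene by [2+2]/retro-[2+2] and release ethylene, which makes the C4=C5 bond. The closest known reaction type is RCM macrocyclisation to trisubstituted cycloalkenes in medium carbocycles. The only ring closed is the ten-membered carbocycle, by alkene-forming closure between C4 and C5, the lactone being already in place and untouched. No stereocentre is formed; the new stereoelement is the alkene geometry, and Z is expected because the E-trisubstituted cyclodecene between the C3 and C6 stereocentres is more strained and reversible metathesis should funnel material to Z. The step needs cyclisation over oligomerisation, chemoselectivity over the exocyclic C11=C13 methylene and no Ru–H isomerisation of the C3 allylic alcohol; high dilution, the electron-poor 1,1-disubstituted character of the methylene lactone, the activating free C3 hydroxyl and the benzoquinone additive should secure these. The trans lactone holds the C6 vinyl group and the C7 side chain on adjacent carbons, which shortens the chain that has to fold.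

Step 16
Reactants: 25 (3aR,4R,6R,9R,10Z,11aR)-9-hydroxy-6,10-dimethyl-3-methylidene-2,7-dioxo-6-(triethylsilyloxy)-2,3,3a,4,5,6,7,8,9,11a-decahydrocyclodeca[b]furan-4-yl 3-methylbutanoate
Product: 26 (3aR,4R,6R,9R,10Z,11aR)-6,9-dihydroxy-6,10-dimethyl-3-methylidene-2,7-dioxo-2,3,3a,4,5,6,7,8,9,11a-decahydrocyclodeca[b]furan-4-yl 3-methylbutanoate (target)
Conditions: HF·pyridine, pyridine/THF, 0 °C
Reagents that add atoms: none
Why: HF·pyridine cleaves the tertiary triethylsilyl ether under mildly acidic, non-basic conditions that should spare the β-hydroxy ketone (no retro-aldol), the α-ketol, the isovalerate and the Michael-acceptor lactone.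

Compound list
1 | (5S)-5-(hydroxymethyl)oxolan-2-one | O=C1CC[C@@H](CO)O1 | starting material
2 | (2S)-5-oxooxolane-2-carbaldehyde | O=C[C@@H]1CCC(=O)O1 | intermediate
3 | (5S)-5-ethenyloxolan-2-one | C=C[C@@H]1CCC(=O)O1 | intermediate
4 | lithium enolate of 3 (not isolated) | [Li]OC1=CC[C@@H](C=C)O1 | intermediate
5 | (5S)-5-ethenyl-3-(phenylselanyl)oxolan-2-one, both C3 epimers | C=C[C@@H]1CC([Se]c2ccccc2)C(=O)O1 | intermediate
6 | lithium enolate of 5 (not isolated) | [Li]OC1=C([Se]c2ccccc2)C[C@@H](C=C)O1 | intermediate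
7 | (5S)-5-ethenyl-3-(hydroxymethyl)-3-(phenylselanyl)oxolan-2-one, both C3 epimers | C=C[C@@H]1CC(CO)([Se]c2ccccc2)C(=O)O1 | intermediate
8 | selenoxide of 7 (not isolated) | C=C[C@@H]1CC(CO)([Se](=O)c2ccccc2)C(=O)O1 | intermediate
9 | (5R)-5-ethenyl-3-(hydroxymethyl)furan-2(5H)-one | C=C[C@@H]1C=C(CO)C(=O)O1 | intermediate
10 | (5R)-3-(bromomethyl)-5-ethenylfuran-2(5H)-one | C=C[C@@H]1C=C(CBr)C(=O)O1 | intermediate
11 | (2R)-2-hydroxy-2-methylbutanedioic acid, (R)-citramalic acid | OC(=O)[C@](C)(O)CC(=O)O | starting material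
12 | 2-[(4R)-2,2,4-trimethyl-5-oxo-1,3-dioxolan-4-yl]acetic acid | OC(=O)C[C@@]1(C)OC(C)(C)OC1=O | intermediate
13 | (5R)-5-(2-hydroxyethyl)-2,2,5-trimethyl-1,3-dioxolan-4-one (not isolated) | OCC[C@@]1(C)OC(C)(C)OC1=O | intermediate
14 | (3R)-3-hydroxy-3-methyloxolan-2-one | O=C1OCC[C@@]1(C)O | intermediate
15 | (3R)-3-methyl-3-(triethylsilyloxy)oxolan-2-one | O=C1OCC[C@@]1(C)O[Si](CC)(CC)CC | intermediate
16 | (3R)-5-hydroxy-3-methyl-3-(triethylsilyloxy)pentan-2-one | CC(=O)[C@](C)(O[Si](CC)(CC)CC)CCO | intermediate
17 | (3R)-3-methyl-4-oxo-3-(triethylsilyloxy)pentanal | CC(=O)[C@](C)(O[Si](CC)(CC)CC)CC=O | intermediate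
18 | bromo{[(5R)-5-ethenyl-2-oxo-2,5-dihydrofuran-3-yl]methyl}zinc (not isolated) | Br[Zn]CC1=C[C@@H](C=C)OC1=O | intermediate
19 | (4R,5R)-5-ethenyl-4-[(1S,3R)-1-hydroxy-3-methyl-4-oxo-3-(triethylsilyloxy)pentyl]-3-methylideneoxolan-2-one | C=C1C(=O)O[C@H](C=C)[C@H]1[C@@H](O)C[C@@](C)(O[Si](CC)(CC)CC)C(C)=O | intermediate
20 | 3-methylbutanoic acid (isovaleric acid) | CC(C)CC(=O)O | starting material
21 | (1R,3R)-1-[(2R,3R)-2-ethenyl-4-methylidene-5-oxooxolan-3-yl]-3-methyl-4-oxo-3-(triethylsilyloxy)pentyl 3-methylbutanoate | C=C1C(=O)O[C@H](C=C)[C@H]1[C@H](OC(=O)CC(C)C)C[C@@](C)(O[Si](CC)(CC)CC)C(C)=O | intermediate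
22 | 2-methylprop-2-enal (methacrolein) | C=C(C)C=O | starting material
23 | diisopinocampheylboron enolate of 21 (not isolated) | C=C1C(=O)O[C@H](C=C)[C@H]1[C@H](OC(=O)CC(C)C)C[C@@](C)(O[Si](CC)(CC)CC)C(=C)OB([C@@H]1C[C@@H]2C[C@H]([C@H]1C)C2(C)C)[C@@H]1C[C@@H]2C[C@H]([C@H]1C)C2(C)C | intermediate
24 | (1R,3R,6R)-1-[(2R,3R)-2-ethenyl-4-methylidene-5-oxooxolan-3-yl]-6-hydroxy-3,7-dimethyl-4-oxo-3-(triethylsilyloxy)oct-7-en-1-yl 3-methylbutanoate | C=C1C(=O)O[C@H](C=C)[C@H]1[C@H](OC(=O)CC(C)C)C[C@@](C)(O[Si](CC)(CC)CC)C(=O)C[C@@H](O)C(C)=C | intermediate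
25 | (3aR,4R,6R,9R,10Z,11aR)-9-hydroxy-6,10-dimethyl-3-methylidene-2,7-dioxo-6-(triethylsilyloxy)-2,3,3a,4,5,6,7,8,9,11a-decahydrocyclodeca[b]furan-4-yl 3-methylbutanoate | C=C1C(=O)O[C@@H]2/C=C(/C)[C@H](O)CC(=O)[C@](C)(O[Si](CC)(CC)CC)C[C@@H](OC(=O)CC(C)C)[C@@H]12 | intermediate
26 | (3aR,4R,6R,9R,10Z,11aR)-6,9-dihydroxy-6,10-dimethyl-3-methylidene-2,7-dioxo-2,3,3a,4,5,6,7,8,9,11a-decahydrocyclodeca[b]furan-4-yl 3-methylbutanoate | C=C1C(=O)O[C@@H]2/C=C(/C)[C@H](O)CC(=O)[C@](C)(O)C[C@@H](OC(=O)CC(C)C)[C@@H]12 | target

Total step count: 16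
Longest linear sequence: 11 steps (steps 1–6 and 12–16, from 1); the citramalate branch is 10 steps (steps 7–16).

Steps most likely to fail

1. Step 15 (ring-closing metathesis). The carbene may be consumed at the C6 vinyl group in intermolecular metathesis (oligomers) because it engages the hindered 1,1-disubstituted C4 alkene too slowly, or the ring may close with E geometry. The fallback sets out from 21 and returns at 25. Step 14 is run with (2E)-2-methylocta-2,7-dienal F1 in place of 22; F1 is made by Wittig reaction of hex-5-enal with 2-(triphenylphosphoranylidene)propanal. This gives the relay triene (1R,3R,6R,7E)-1-[(2R,3R)-2-ethenyl-4-methylidene-5-oxooxolan-3-yl]-6-hydroxy-3,7-dimethyl-4-oxo-3-(triethylsilyloxy)trideca-7,12-dien-1-yl 3-methylbutanoate F2. With the same Ru catalyst the carbene should load at the unhindered terminal alkene of the tail, expel cyclopentene and so be delivered as the C4 alkylidene. That alkylidene then only has to close onto the monosubstituted C6 vinyl group (relay ring-closing metathesis), which gives 25. This changes the substrate and the site of catalyst entry, not the catalyst or temperature.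

2. Step 13 (Mitsunobu inversion). Displacement at the hindered C8 carbinol may be outrun by elimination toward C7 (diene conjugated with the methylene lactone), or the alcohol may be recovered. The fallback sets out from 10 and returns at 21. Bromide 10 is converted with hexabutylditin and Pd(PPh3)4 into (5R)-5-ethenyl-3-[(tributylstannyl)methyl]furan-2(5H)-one F3. BF3·OEt2-promoted addition of F3 to 17 at −78 °C should pass through an open antiperiplanar transition state, which is syn-selective whatever the allyl geometry and again anti to the C6 vinyl group. It should therefore give the 8R alcohol (4R,5R)-5-ethenyl-4-[(1R,3R)-1-hydroxy-3-methyl-4-oxo-3-(triethylsilyloxy)pentyl]-3-methylideneoxolan-2-one F4 directly. Acylation of F4 with isovaleric anhydride and DMAP, with retention, gives 21. The same acylation applies if step 12 itself delivers the 8R alcohol.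

3. Step 14 (boron aldol). Facial selectivity at the aldehyde may be poor, because reagent control in methyl ketone borinates is modest and the C10 silyloxy centre may oppose it. The fallback sets out from 21 and returns at 24. TMSOTf/Et3N converts 21 into the enol silane (1R,3R)-1-[(2R,3R)-2-ethenyl-4-methylidene-5-oxooxolan-3-yl]-3-methyl-3-(triethylsilyloxy)-4-(trimethylsilyloxy)pent-4-en-1-yl 3-methylbutanoate F5. Mukaiyama aldol addition of F5 to 22 under a chiral Ti(IV)–BINOL Lewis acid gives the silyl ether (1R,3R,6R)-1-[(2R,3R)-2-ethenyl-4-methylidene-5-oxooxolan-3-yl]-3,7-dimethyl-4-oxo-3-(triethylsilyloxy)-6-(trimethylsilyloxy)oct-7-en-1-yl 3-methylbutanoate F6. The catalyst enantiomer is chosen for Re-face attack, so the open transition state is under catalyst control. Citric acid in methanol then cleaves the trimethylsilyl ether to give 24.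

Further compounds
F1 | step 15 | (2E)-2-methylocta-2,7-dienal | O=C/C(C)=C/CCCC=C
F2 | step 15 | (1R,3R,6R,7E)-1-[(2R,3R)-2-ethenyl-4-methylidene-5-oxooxolan-3-yl]-6-hydroxy-3,7-dimethyl-4-oxo-3-(triethylsilyloxy)trideca-7,12-dien-1-yl 3-methylbutanoate | C=C1C(=O)O[C@H](C=C)[C@H]1[C@H](OC(=O)CC(C)C)C[C@@](C)(O[Si](CC)(CC)CC)C(=O)C[C@@H](O)/C(C)=C/CCCC=C
F3 | step 13 | (5R)-5-ethenyl-3-[(tributylstannyl)methyl]furan-2(5H)-one | C=C[C@@H]1C=C(C[Sn](CCCC)(CCCC)CCCC)C(=O)O1
F4 | step 13 | (4R,5R)-5-ethenyl-4-[(1R,3R)-1-hydroxy-3-methyl-4-oxo-3-(triethylsilyloxy)pentyl]-3-methylideneoxolan-2-one | C=C1C(=O)O[C@H](C=C)[C@H]1[C@H](O)C[C@@](C)(O[Si](CC)(CC)CC)C(C)=O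
F5 | step 14 | (1R,3R)-1-[(2R,3R)-2-ethenyl-4-methylidene-5-oxooxolan-3-yl]-3-methyl-3-(triethylsilyloxy)-4-(trimethylsilyloxy)pent-4-en-1-yl 3-methylbutanoate | C=C1C(=O)O[C@H](C=C)[C@H]1[C@H](OC(=O)CC(C)C)C[C@@](C)(O[Si](CC)(CC)CC)C(=C)O[Si](C)(C)C
F6 | step 14 | (1R,3R,6R)-1-[(2R,3R)-2-ethenyl-4-methylidene-5-oxooxolan-3-yl]-3,7-dimethyl-4-oxo-3-(triethylsilyloxy)-6-(trimethylsilyloxy)oct-7-en-1-yl 3-methylbutanoate | C=C1C(=O)O[C@H](C=C)[C@H]1[C@H](OC(=O)CC(C)C)C[C@@](C)(O[Si](CC)(CC)CC)C(=O)C[C@@H](O[Si](C)(C)C)C(C)=C
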